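**Retrosynthetic overview**

1. Feature: in the oxolane ring (O1, C2, C3, C4, C5) the C4 hydroxyl, the C3 hydroxymethyl and the C2 aryl group lie on one face. A CH2 unit held on the C4 oxygen by silicon can therefore be passed to C3 on that face, and C2 then takes its hydrogen from the opposite face.
2. C3–CH2OH and C2–H: Tamao oxidation of oxasilolane 17, which comes from 5-exo radical closure of the (bromomethyl)dimethylsilyl ether 16 of enol ether 14 (C2=C3).
3. 14: the C2–aryl bond by Negishi coupling of metalated dihydrofuranol 10 with aryl iodide 11. The oxolane ring of 10 is closed from alkynediol 9 through a molybdenum vinylidene under amine buffer, because π-acid closure of an aryl alkynediol would dehydrate the tertiary allylic alcohol to a furan.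
4. 9: from allylic alcohol 5 by Sharpless epoxidation (sets C4, the only catalyst-controlled stereocentre), oxidation, Ohira–Bestmann alkynylation and hydroxide opening at CH2; 5 from benzylic chloride 1 and propargyl alcohol 2.
5. Ring order: oxolane ring (step 6), then the temporary oxasilolane ring (step 9), which is opened again in step 10.

Key step: step 9

Remark: 1,2-bis(benzyloxy)-4-iodobenzene (11) is assumed to be purchasable; the labels O1 and C2–C5 always mean the oxolane atoms of the target.

**Route**

Step 1
Reactants: 1 3,4-dimethoxybenzyl chloride; 2 prop-2-yn-1-ol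
Product: 5 2-(3,4-dimethoxybenzyl)prop-2-en-1-ol, via benzylic Grignard reagent 3 (not isolated), via alkenylmagnesium alkoxide 4 (not isolated)
Conditions: Mg, THF, 0 °C (slow addition of 1); then 2 (0.4 equiv), CuI (10 mol%), THF–toluene, 0 to 40 °C; aq NH4Cl
Reagents that add atoms: none
Why: Copper-catalysed anti-carbomagnesiation of the magnesium alkoxide of propargyl alcohol places the benzyl group on the internal carbon and magnesium on the terminal carbon of a chelated alkenylmagnesium, which is protonated on work-up; no stereocentre is formed.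

Step 2
Reactants: 5 2-(3,4-dimethoxybenzyl)prop-2-en-1-ol
Product: 6 (R)-[2-(3,4-dimethoxybenzyl)oxiran-2-yl]methanol
Conditions: Ti(OiPr)4 (10 mol%), D-(−)-diisopropyl tartrate (12 mol%), t-BuOOH, 4 Å molecular sieves, CH2Cl2, −20 °C
Reagents that add atoms: tert-butyl hydroperoxide, CC(C)(C)OO
Why: Katsuki–Sharpless asymmetric epoxidation, in which the D-(−)-tartrate catalyst delivers oxygen to the alkene face that gives the 2R epoxy alcohol (L-(+)-tartrate gives the 2S series), so the future C4 stereocentre is set by the catalyst.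

Step 3
Reactants: 6 (R)-[2-(3,4-dimethoxybenzyl)oxiran-2-yl]methanol
Product: 7 (S)-2-(3,4-dimethoxybenzyl)oxirane-2-carbaldehyde
Conditions: Dess–Martin periodinane, NaHCO3, CH2Cl2, 0 °C to rt; used crude
Reagents that add atoms: none
Why: Dess–Martin oxidation under bicarbonate buffer spares the acid-sensitive 2,2-disubstituted epoxide, and the α-carbon is quaternary and cannot epimerise (the descriptor changes only through the priority order).

Step 4
Reactants: 7 (S)-2-(3,4-dimethoxybenzyl)oxirane-2-carbaldehyde
Product: 8 (R)-2-(3,4-dimethoxybenzyl)-2-ethynyloxirane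
Conditions: dimethyl (1-diazo-2-oxopropyl)phosphonate, K2CO3, MeOH, 0 °C to rt
Reagents that add atoms: dimethyl (1-diazo-2-oxopropyl)phosphonate, COP(=O)(OC)C(=[N+]=[N-])C(C)=O
Why: Ohira–Bestmann (Seyferth–Gilbert) homologation, in which the diazophosphonate anion adds to the aldehyde and loss of dimethyl phosphate and N2 with a 1,2-hydrogen shift gives the terminal alkyne without touching the quaternary centre.

Step 5
Reactants: 8 (R)-2-(3,4-dimethoxybenzyl)-2-ethynyloxirane
Product: 9 (R)-2-(3,4-dimethoxybenzyl)but-3-yne-1,2-diol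
Conditions: KOH, DMSO–H2O (4:1), 70 °C
Reagents that add atoms: water, O
Why: Hydroxide opens the epoxide by SN2 attack at the unsubstituted CH2 carbon, so the C–O bond at the quaternary propargylic centre is never broken and its configuration is retained.

Step 6
Reactants: 9 (R)-2-(3,4-dimethoxybenzyl)but-3-yne-1,2-diol
Product: 10 (R)-3-(3,4-dimethoxybenzyl)-2,3-dihydrofuran-3-ol
Conditions: Mo(CO)6 (25 mol%), Et3N, Et2O, hν (350 nm), rt
Reagents that add atoms: none
Why: Alkynol cycloisomerisation through a molybdenum vinylidene, in which photogenerated Et3N·Mo(CO)5 isomerises the terminal alkyne to the vinylidene, the primary hydroxyl (the only one that can reach it in a five-membered ring) adds to its α-carbon, and protonation releases the endocyclic enol ether in an amine-buffered medium that does not ionise the tertiary allylic alcohol.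

Step 7
Reactants: 10 (R)-3-(3,4-dimethoxybenzyl)-2,3-dihydrofuran-3-ol; 11 1,2-bis(benzyloxy)-4-iodobenzene
Product: 14 (R)-5-[3,4-bis(benzyloxy)phenyl]-3-(3,4-dimethoxybenzyl)-2,3-dihydrofuran-3-ol, via dilithio enol ether 12 (not isolated), via alkenylzinc chloride 13 (not isolated)
Conditions: t-BuLi (2.2 equiv), THF, −78 to −30 °C; ZnCl2, −30 to 0 °C; 11, Pd(PPh3)4 (5 mol%), rt; aq NaHCO3, handled base-washed and not stored
Reagents that add atoms: none
Why: After the hydroxyl is deprotonated, the α-alkoxyvinyl C–H at C2 is the most acidic C–H and is lithiated at low temperature (α-metalation of cyclic enol ethers), and transmetalation to zinc followed by Negishi coupling forms the C2–aryl bond while the C4 stereocentre stays untouched.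

Step 8
Reactants: 14 (R)-5-[3,4-bis(benzyloxy)phenyl]-3-(3,4-dimethoxybenzyl)-2,3-dihydrofuran-3-ol; 15 (bromomethyl)chlorodimethylsilane
Product: 16 (R)-{[5-(3,4-bis(benzyloxy)phenyl)-3-(3,4-dimethoxybenzyl)-2,3-dihydrofuran-3-yl]oxy}(bromomethyl)dimethylsilane
Conditions: imidazole, DMF, 0 °C to rt; pentane/aq NaHCO3 work-up, used crude
Reagents that add atoms: none
Why: Imidazole-promoted silylation of the tertiary alcohol by the unhindered chlorosilane (ordinary silyl ether formation) puts the radical precursor on the C4 oxygen under basic conditions that leave the enol ether and the allylic C–O bond intact.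

Step 9
Reactants: 16 (R)-{[5-(3,4-bis(benzyloxy)phenyl)-3-(3,4-dimethoxybenzyl)-2,3-dihydrofuran-3-yl]oxy}(bromomethyl)dimethylsilane
Product: 17 cis-fused oxasilolane, that is (2R,3R,4R)-2-[3,4-bis(benzyloxy)phenyl]-4-(3,4-dimethoxybenzyl)oxolane whose C3–CH2 and C4–O are joined through SiMe2
Conditions: Bu3SnH (1.5 equiv, slow addition), AIBN (0.2 equiv), 2,6-di-tert-butylpyridine (0.2 equiv), PhH, 80 °C, 0.02 M
Reagents that add atoms: none
Why: The tributyltin radical abstracts bromine to give the α-silylmethyl radical, which adds 5-exo-trig to C3 of the enol ether, forming the C3–CH2 bond and closing the oxasilolane ring, and the resulting C2 radical (stabilised by O1 and the aryl ring) is reduced by Bu3SnH, which carries the chain. This is the established silicon-tethered radical cyclisation of (bromomethyl)dimethylsilyl ethers of allylic alcohols, which has also been run on cyclic enol ethers. The short tether can reach C3 only on the face of the C4 oxygen, so the new ring is cis-fused and C3 is set by C4. At C2 the hydrogen atom should arrive on the convex face of the bicycle, anti to the vicinal C3–CH2 bond, which leaves the aryl group cis to the C3 and C4 substituents as the target requires. The step needs 5-exo over 6-endo closure and ring closure over direct reduction; C2 is fully substituted, attack at C3 gives the doubly stabilised radical, and the stannane is kept dilute. The medium stays neutral and a hindered pyridine takes up traces of HBr, so the tertiary allylic silyl ether is not ionised towards the furan.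

Step 10
Reactants: 17 cis-fused oxasilolane
Product: 18 (3R,4R,5R)-5-[3,4-bis(benzyloxy)phenyl]-3-(3,4-dimethoxybenzyl)-4-(hydroxymethyl)oxolan-3-ol
Conditions: H2O2 (30% aq), KF, KHCO3, THF–MeOH (1:1), rt to 40 °C
Reagents that add atoms: hydrogen peroxide, OO
Why: Tamao oxidation, in which fluoride- and bicarbonate-activated peroxide converts the CH2–Si bond of the alkoxysilane into CH2–OH and hydrolysis of the Si–O bond frees the tertiary alcohol, with no stereocentre involved.

Step 11
Reactants: 18 (3R,4R,5R)-5-[3,4-bis(benzyloxy)phenyl]-3-(3,4-dimethoxybenzyl)-4-(hydroxymethyl)oxolan-3-ol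
Product: 19 (3R,4R,5R)-5-(3,4-dihydroxyphenyl)-3-(3,4-dimethoxybenzyl)-4-(hydroxymethyl)oxolan-3-ol (CNP0115253.1)
Conditions: H2 (1 atm), 10% Pd/C, EtOAc–MeOH, rt; work-up under argon
Reagents that add atoms: none
Why: Catalytic hydrogenolysis of the two aryl benzyl ethers, which under neutral conditions at atmospheric pressure should cleave well before the ring C2–O1 benzylic bond, leaves all three stereocentres untouched.

**Compound list**

1 | 3,4-dimethoxybenzyl chloride | COc1ccc(CCl)cc1OC | starting material
2 | prop-2-yn-1-ol | C#CCO | starting material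
3 | (3,4-dimethoxybenzyl)magnesium chloride | COc1ccc(C[Mg]Cl)cc1OC | intermediate
4 | chloromagnesium (Z)-3-(chloromagnesio)-2-(3,4-dimethoxybenzyl)prop-2-en-1-olate | COc1ccc(C/C(CO[Mg]Cl)=C/[Mg]Cl)cc1OC | intermediate
5 | 2-(3,4-dimethoxybenzyl)prop-2-en-1-ol | COc1ccc(CC(=C)CO)cc1OC | intermediate
6 | (R)-[2-(3,4-dimethoxybenzyl)oxiran-2-yl]methanol | COc1ccc(C[C@]2(CO)OC2)cc1OC | intermediate
7 | (S)-2-(3,4-dimethoxybenzyl)oxirane-2-carbaldehyde | COc1ccc(C[C@]2(C=O)OC2)cc1OC | intermediate
8 | (R)-2-(3,4-dimethoxybenzyl)-2-ethynyloxirane | COc1ccc(C[C@]2(C#C)OC2)cc1OC | intermediate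
9 | (R)-2-(3,4-dimethoxybenzyl)but-3-yne-1,2-diol | COc1ccc(C[C@](O)(CO)C#C)cc1OC | intermediate
10 | (R)-3-(3,4-dimethoxybenzyl)-2,3-dihydrofuran-3-ol | COc1ccc(C[C@]2(O)COC=C2)cc1OC | intermediate
11 | 1,2-bis(benzyloxy)-4-iodobenzene | Ic1ccc(OCc2ccccc2)c(OCc3ccccc3)c1 | starting material
12 | lithium (R)-3-(3,4-dimethoxybenzyl)-5-lithio-2,3-dihydrofuran-3-olate | COc1ccc(C[C@]2(O[Li])COC([Li])=C2)cc1OC | intermediate
13 | lithium (R)-5-(chlorozincio)-3-(3,4-dimethoxybenzyl)-2,3-dihydrofuran-3-olate | COc1ccc(C[C@]2(O[Li])COC([Zn]Cl)=C2)cc1OC | intermediate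
14 | (R)-5-[3,4-bis(benzyloxy)phenyl]-3-(3,4-dimethoxybenzyl)-2,3-dihydrofuran-3-ol | COc1ccc(C[C@]2(O)COC(c3ccc(OCc4ccccc4)c(OCc5ccccc5)c3)=C2)cc1OC | intermediate
15 | (bromomethyl)chlorodimethylsilane | C[Si](C)(Cl)CBr | starting material
16 | (R)-{[5-(3,4-bis(benzyloxy)phenyl)-3-(3,4-dimethoxybenzyl)-2,3-dihydrofuran-3-yl]oxy}(bromomethyl)dimethylsilane | COc1ccc(C[C@]2(O[Si](C)(C)CBr)COC(c3ccc(OCc4ccccc4)c(OCc5ccccc5)c3)=C2)cc1OC | intermediate
17 | cis-fused oxasilolane: (2R,3R,4R)-2-[3,4-bis(benzyloxy)phenyl]-4-(3,4-dimethoxybenzyl)oxolane with C3–CH2–SiMe2–O–C4 bridge | COc1ccc(C[C@]23CO[C@@H](c4ccc(OCc5ccccc5)c(OCc6ccccc6)c4)[C@H]2C[Si](C)(C)O3)cc1OC | intermediate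
18 | (3R,4R,5R)-5-[3,4-bis(benzyloxy)phenyl]-3-(3,4-dimethoxybenzyl)-4-(hydroxymethyl)oxolan-3-ol | COc1ccc(C[C@]2(O)CO[C@@H](c3ccc(OCc4ccccc4)c(OCc5ccccc5)c3)[C@H]2CO)cc1OC | intermediate
19 | (3R,4R,5R)-5-(3,4-dihydroxyphenyl)-3-(3,4-dimethoxybenzyl)-4-(hydroxymethyl)oxolan-3-ol | COc1ccc(C[C@]2(O)CO[C@@H](c3ccc(O)c(O)c3)[C@H]2CO)cc1OC | target

**Step count and risks**

Total step count: 11. Longest linear sequence: 11 steps (1 or 2 to 19).

Step 9. Hydrogen-atom transfer to the planar, doubly stabilised C2 radical may lose facial selectivity, because the C4 benzyl group also projects over the convex face; 17 would then be formed together with its C2 epimer. Slow chain transfer to this radical could also let the bromide be reduced before ring closure.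

Step 7. The second deprotonation may not stay on the enol ether: ortho-lithiation of the dimethoxyarene and ring opening of the alkoxide-bearing α-lithio enol ether can compete, and zinc halides may promote loss of water from the coupled product. The fallback metalates a protected monoanion and couples under neutral Stille conditions. From 10, TMSCl and imidazole in DMF give the trimethylsilyl ether of 10 F1. t-BuLi (1.3 equiv, THF, −78 to −30 °C) and Bu3SnCl give the 5-tributylstannyl enol ether F2. Stille coupling with 11 (Pd2(dba)3, AsPh3, CuI, DMF, rt) gives the trimethylsilyl ether of 14 F3. K2CO3 in MeOH at 0 °C removes the silyl group and the route is rejoined at 14.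

Step 6. The molybdenum cycle may stall, through loss of the photogenerated amine–carbonyl catalyst or its coordination by the 1,2-diol, leaving 9 unconverted. In the fallback the aryl group is attached before ring closure and the ring is closed on the internal alkyne with a π-acid; the tertiary oxygen is silylated first, because a free 3-yne-1,2-diol would lose water to the furan under such catalysis. From 9, Sonogashira coupling with 11 (Pd(PPh3)2Cl2, CuI, Et3N, THF, rt) gives the aryl alkynediol F4. TESOTf and 2,6-lutidine (CH2Cl2, −78 to 0 °C) give the bis(triethylsilyl) ether F5. PPTS in MeOH–CH2Cl2 at 0 °C frees only the primary hydroxyl and gives the tertiary triethylsilyl ether F6. Ph3PAuNTf2 (2 mol%) with solid NaHCO3 in CH2Cl2 at 0 °C should effect the 5-endo-dig cycloisomerisation of this homopropargylic alcohol to the triethylsilyl ether of 14 F7. TBAF in THF at 0 °C gives 14; this bypasses steps 6 and 7.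

Further compounds
F1 | step 7 | (R)-{[3-(3,4-dimethoxybenzyl)-2,3-dihydrofuran-3-yl]oxy}trimethylsilane | COc1ccc(C[C@]2(O[Si](C)(C)C)COC=C2)cc1OC
F2 | step 7 | (R)-tributyl[4-(3,4-dimethoxybenzyl)-4-(trimethylsilyloxy)-4,5-dihydrofuran-2-yl]stannane | COc1ccc(C[C@]2(O[Si](C)(C)C)COC([Sn](CCCC)(CCCC)CCCC)=C2)cc1OC
F3 | step 7 | trimethylsilyl ether of 14 | COc1ccc(C[C@]2(O[Si](C)(C)C)COC(c3ccc(OCc4ccccc4)c(OCc5ccccc5)c3)=C2)cc1OC
F4 | step 6 | (R)-4-[3,4-bis(benzyloxy)phenyl]-2-(3,4-dimethoxybenzyl)but-3-yne-1,2-diol | COc1ccc(C[C@](O)(CO)C#Cc2ccc(OCc3ccccc3)c(OCc4ccccc4)c2)cc1OC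
F5 | step 6 | bis(triethylsilyl) ether of F4 | COc1ccc(C[C@](O[Si](CC)(CC)CC)(CO[Si](CC)(CC)CC)C#Cc2ccc(OCc3ccccc3)c(OCc4ccccc4)c2)cc1OC
F6 | step 6 | 2-O-triethylsilyl ether of F4 with free primary hydroxyl | COc1ccc(C[C@](O[Si](CC)(CC)CC)(CO)C#Cc2ccc(OCc3ccccc3)c(OCc4ccccc4)c2)cc1OC
F7 | step 6 | triethylsilyl ether of 14 | COc1ccc(C[C@]2(O[Si](CC)(CC)CC)COC(c3ccc(OCc4ccccc4)c(OCc5ccccc5)c3)=C2)cc1OC
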